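**Assumptions:** The target is the (2R,3R)-trans dihydroflavonol, with the CIP descriptors read from the given SMILES. It carries an (E)-geranyl group at C-6, a 3'-OH and a 4'-OMe. All steps use free phenols without protecting groups. The cinchona-ammonium catalyst is commercial. The pseudo-enantiomer that gives (2R,3R) has to be found by screening.

## Retrosynthetic overview
1. The target is a 2,3-trans dihydroflavonol. One oxidative 6-endo cyclization (Algar–Flynn–Oyamada type: chalcone epoxidation, then phenoxide opening) of a 2'-hydroxychalcone forms the only new ring, the pyranone C-ring, and sets both stereocenters.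
2. That chalcone comes from Claisen–Schmidt condensation of 3-geranylphloroacetophenone with isovanillin.
3. 3-Geranylphloroacetophenone comes from mono-C-geranylation of symmetric phloroacetophenone with geranyl bromide. Only one mono-C-alkyl regioisomer exists.
4. Rings A and B enter as intact arenes. Geranyl is installed before cyclization, and C-6 versus C-8 is set by ring closure through the less hindered 6'-OH.

## Route

**Step 1**
Reactants: **1** 2,4,6-trihydroxyacetophenone (phloroacetophenone); **2** geranyl bromide ((2E)-1-bromo-3,7-dimethylocta-2,6-diene)
Product: **3** 1-(3-geranyl-2,4,6-trihydroxyphenyl)ethan-1-one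
Conditions: **1** (1.5 equiv), KOH (2.0 equiv), **2** (1.0 equiv), MeOH/H2O, 0 °C → rt, 4 h; chromatography to remove recovered **1** and bis-geranyl product
Reagents that add atoms: geranyl bromide, BrC/C=C(\C)CCC=C(C)C (reactant **2**)
Why: Base-mediated C-alkylation of a phloroglucinol-type phenolate in protic solvent proceeds through its dearomatized keto tautomer. This is an SN2 attack on the geranyl α-carbon that retains the E-alkene. Because **1** is symmetric, the two free ring positions are equivalent and only one mono-C-alkyl regioisomer forms. Excess **1** and sub-stoichiometric bromide limit dialkylation.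

**Step 2**
Reactants: **3**; **4** isovanillin (3-hydroxy-4-methoxybenzaldehyde)
Product: **5** (E)-1-(3-geranyl-2,4,6-trihydroxyphenyl)-3-(3-hydroxy-4-methoxyphenyl)prop-2-en-1-one
Conditions: KOH (8 equiv), EtOH/H2O, 0 °C → 50 °C, 24 h, N2; cold acidification to pH 5, immediate extraction
Reagents that add atoms: none (isovanillin is reactant **4**; only H2O is lost)
Why: This is a Claisen–Schmidt aldol condensation. The acetophenone enolate adds to the aldehyde, and dehydration gives the thermodynamically favored E-enone. The geranyl alkenes are inert to base. Any flavanone formed on work-up ring-opens back to the chalcone phenolate under the basic conditions of step 3.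

**Step 3**
Reactants: **5**; **6** N-(9-anthracenylmethyl)cinchoninium or -cinchonidinium bromide (chiral phase-transfer catalyst)
Product: **7** 4'-O-methyldiplacol, (2R,3R)-3,5,7,3'-tetrahydroxy-4'-methoxy-6-geranylflavanone
Conditions: **6** (10 mol%), 30% aq. H2O2 (6 equiv), K2CO3 (3 equiv), toluene/H2O, 0 °C, 48 h; quench with aq. NH4Cl to pH 5, then chromatography
Reagents that add atoms: hydrogen peroxide, OO (supplies the C-3 oxygen); catalyst **6** is not incorporated
Why: The chiral ammonium hydroperoxide ion pair performs an enantioface-selective Weitz–Scheffer epoxidation of the enone. This gives the (αR,βS)-trans-epoxide. The 6'-phenoxide then opens it 6-endo at the benzylic carbon with inversion. That makes C-2 R and retains C-3 R, and anti-opening of a trans-epoxide gives the 2,3-trans ring, with Ar and OH diequatorial. Any C-3 epimer equilibrates to trans through the enol. The 6'-OH, flanked only by H, closes the ring in preference to the 2'-OH next to the geranyl group, so the 6-geranyl isomer forms.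
Proposed new method: an enantioselective Algar–Flynn–Oyamada reaction on an unprotected, geranylated phloroglucinol chalcone. The mechanistic reasoning is the epoxide pathway, with the absolute configuration set by the chiral ion pair and the trans relationship set by inversion at the benzylic carbon. The closest known reactions are the cinchona-ammonium-catalysed asymmetric AFO reaction and the phase-transfer Weitz–Scheffer epoxidation of chalcones. The catalyst pseudo-enantiomer (cinchoninium or cinchonidinium) must be chosen empirically to give the (2R,3R) antipode.

## Compound list
1 | 2,4,6-trihydroxyacetophenone (phloroacetophenone) | CC(=O)c1c(O)cc(O)cc1O | starting material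
2 | geranyl bromide, (2E)-1-bromo-3,7-dimethylocta-2,6-diene | BrC/C=C(\C)CCC=C(C)C | starting material
3 | 1-(3-geranyl-2,4,6-trihydroxyphenyl)ethan-1-one | CC(=O)c1c(O)cc(O)c(C/C=C(\C)CCC=C(C)C)c1O | intermediate
4 | isovanillin, 3-hydroxy-4-methoxybenzaldehyde | COc1ccc(C=O)cc1O | starting material
5 | (E)-1-(3-geranyl-2,4,6-trihydroxyphenyl)-3-(3-hydroxy-4-methoxyphenyl)prop-2-en-1-one | COc1ccc(/C=C/C(=O)c2c(O)cc(O)c(C/C=C(\C)CCC=C(C)C)c2O)cc1O | intermediate
6 | N-(9-anthracenylmethyl)cinchoninium or -cinchonidinium bromide (commercial chiral phase-transfer catalyst; stereocenters left unspecified in the SMILES) | C=CC1C[N+]2(Cc3c4ccccc4cc4ccccc34)CCC1CC2C(c1ccnc2ccccc12)O.[Br-] | starting material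
7 | 4'-O-methyldiplacol, (2R,3R)-6-geranyl-3,5,7,3'-tetrahydroxy-4'-methoxyflavanone | COc1ccc([C@H]2Oc3cc(O)c(C/C=C(\C)CCC=C(C)C)c(O)c3C(=O)[C@@H]2O)cc1O | target

## Summary
Total steps: 3. Longest linear sequence: 3 (1 → 3 → 5 → 7).

**Three steps most likely to fail**
1. **Step 3 (enantioselective AFO).** Risks are low ee, aurone or over-oxidation products (the polyphenolate deactivates the enone), and an 8-geranyl regioisomer from closure through the 2'-OH.
   Fallback: run the AFO racemically (NaOH, aq. H2O2, EtOH), then separate the regioisomer and resolve the (2R,3R) enantiomer by preparative chiral-phase HPLC.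
2. **Step 2 (Claisen–Schmidt on the unprotected polyphenol).** The phenolate-deactivated ketone and aldehyde can give low conversion, retro-aldol, or premature flavanone formation.
   Fallback: protect the 2'- and 4'-OH groups of **3** as MOM ethers, leaving the chelated 6'-OH free so that cyclization still occurs on the correct side. Condense with 3-O-MOM-isovanillin under NaOH/EtOH, then run the AFO and remove the MOM groups at the end with MgBr2·OEt2/Me2S, which spares the geranyl alkenes.
3. **Step 1 (mono-C-geranylation).** Bis-alkylation, O-alkylation and modest yield are the risks.
   Fallback: reverse the order. Geranylate phloroglucinol (1,3,5-trihydroxybenzene) to give 2-geranylphloroglucinol, then acetylate it with AcCl/AlCl3 or Ac2O/BF3·OEt2 at low temperature. The two free ring positions are equivalent, so this also gives **3**.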